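## Plan

1. Numbering (gibberellane type): ring A = C1–C5, C10; five-membered ring B = C5, C6, C8, C9, C10; ring C = C8, C9, C11–C14; ring D = C8, C13–C16; C7 = CH2OH on C6, C18/C19 = CH3/CO2H on C4, C20 = CH3 on C10, C17 = CH3 on C16.
2. Retrosynthesis: the C3 alcohol and the C11–C12 single bond go back to a 3-ketone and a C11=C12 alkene. C4–C5 and C9–C10 are then cut together. The target allows this because C4 lies between the C3 oxygen and the C19 carboxyl (the radical site of a 2-methyl-3-oxo ester) and C10 is the methyl-bearing quaternary carbon shared by ring A and five-membered ring B, next to C9 of the bicyclo[3.2.1]octane.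
3. The open precursor is cut at C1–C2 (acetoacetate dianion), C5=C10 (Wittig) and C6–C7 (aldol with formaldehyde); the bicyclooctene is cut at C13–C16 (reductive aldol) and C6–C8 (allylation of a phenol).
4. Forward: rings C and D first (dearomatising allylation, reductive aldol); then 1,3-transposition and removal of the phenol oxygen so that the alkene ends at C9=C11; chain building from the allyl group; rings A and B last in one radical cascade; ketone reduction and global hydrogenation.
5. Stereochemistry: C8, C13 and C16 from the ligand-controlled desymmetrising reductive aldol (chelated chair for C16); C6 from the prolinol catalyst; C5, C4, C10 and C9 in the cascade from C6 (A(1,3) strain), the chair and the C8 tether; C3 from equatorial hydride attack.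

Key step: step 16

Assumption: the sense of induction of the copper hydride catalyst in step 2 cannot be predicted for this substrate; the DTBM-SEGPHOS enantiomer that leads to the drawn series is assigned from the first run.

Remark: exo means on the side of the one-carbon bridge C14; endo means on the side of the C15–C16 bridge (for C9–C12) or of the C9–C11–C12 bridge (for C16).

## Route

Step 1
Reactants: 1 1-(4-hydroxyphenyl)propan-2-one; 2 allyltrimethylsilane
Product: 3 4-allyl-4-(2-oxopropyl)cyclohexa-2,5-dien-1-one
Conditions: PhI(OAc)2, (CF3)2CHOH, −15 °C → rt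
Reagents that add atoms: none
Why: oxidative dearomatisation of the phenol by PhI(OAc)2 gives a phenoxenium ion that the allylsilane traps at the para carbon (Hosomi–Sakurai-type allylation, the fluoro alcohol stabilising the cation), so the future C8 becomes quaternary while the product stays achiral.

Step 2
Reactants: 3 4-allyl-4-(2-oxopropyl)cyclohexa-2,5-dien-1-one
Product: 5 5-allyl-7-endo-hydroxy-7-exo-methylbicyclo[3.2.1]oct-3-en-2-one (12-ketone, C9=C11, allyl on C8, 16-OH endo), via silyl ether 4 (not isolated)
Conditions: Cu(OAc)2·H2O (5 mol %), DTBM-SEGPHOS (5.5 mol %, the enantiomer that gives 5), (EtO)2MeSiH (1.2 equiv), THF, −20 °C; then AcOH/H2O/THF, rt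
Reagents that add atoms: none
Why: Proposed new method: a ligated copper hydride should add hydride to C14 of one of the two enantiotopic enones, and the copper enolate should close from C13 onto the C16 ketone through a chelated chair (Zimmerman–Traxler type) with the methyl group exo, so C13 and C16 (hydroxyl endo) follow from the ring geometry and C8 from the catalyst's choice of enone; the closest known reaction type is the copper hydride reductive aldol cyclisation of keto enones with chiral bisphosphines, and the untested part is the discrimination between the allyl and 2-oxopropyl groups on C8, for which coordination of the side-chain ketone to copper is counted on to deliver hydride on the face carrying that chain.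

Step 3
Reactants: 5 bicyclic hydroxy enone
Product: 6 16-O-benzyloxymethyl (BOM) ether of 5
Conditions: BnOCH2Cl, i-Pr2NEt, n-Bu4NI (cat.), ClCH2CH2Cl, 50 °C
Reagents that add atoms: benzyl chloromethyl ether, ClCOCc1ccccc1
Why: O-alkylation of the tertiary alcohol by the α-chloro ether (Williamson-type etherification) blocks retro-aldol opening in step 4 and capture of C11 by O16 in step 16, and the group leaves by hydrogenolysis in the last step.

Step 4
Reactants: 6 BOM-protected enone
Product: 7 9,11-exo-epoxy 12-ketone
Conditions: 30 % aq. H2O2, NaOH (cat.), MeOH, 0 °C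
Reagents that add atoms: hydrogen peroxide, OO
Why: Weitz–Scheffer nucleophilic epoxidation: hydroperoxide should add to C9 from the exo face (the C15–C16 bridge covers the other) and close to the epoxide, the isolated allyl alkene being inert to a nucleophilic oxidant; the C9 and C11 stereocentres are not carried to the target.

Step 5
Reactants: 7 epoxy ketone
Product: 8 allylic alcohol with 9-exo-OH and C11=C12
Conditions: N2H4·H2O, AcOH, MeOH, 0 °C → rt, under Ar
Reagents that add atoms: none
Why: Wharton transposition: the hydrazone of the C12 ketone opens the epoxide and loses N2, leaving the oxygen on C9 and the alkene at C11=C12, while argon keeps diimide from forming and reducing the allyl group.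

Step 6
Reactants: 8 allylic alcohol
Product: 9 transposed enone (C9=O, C11=C12)
Conditions: Dess–Martin periodinane, CH2Cl2, rt
Reagents that add atoms: none
Why: Dess–Martin oxidation of the hindered secondary allylic alcohol completes the 1,3-transposition of the original carbonyl from C12 to C9.

Step 7
Reactants: 9 transposed enone
Product: 11 enol triflate C9(OTf)=C11 with C12 as CH2, via lithium enolate 10 (not isolated)
Conditions: LiBH(s-Bu)3, THF, −78 °C; then PhNTf2, −78 → 0 °C
Reagents that add atoms: N-phenylbis(trifluoromethanesulfonimide), O=S(=O)(N(c1ccccc1)S(=O)(=O)C(F)(F)F)C(F)(F)F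
Why: conjugate reduction of the β-unsubstituted cyclohexenone (1,2-attack at C9 is shielded by the quaternary C8) gives the C9 enolate as the only possible regioisomer, and O-triflation fixes the double bond at C9=C11.

Step 8
Reactants: 11 enol triflate
Product: 12 aldehyde (C8–CH2–CHO, enol triflate kept)
Conditions: OsO4 (2 mol %), NaIO4, 2,6-lutidine, dioxane/H2O 3:1, rt
Reagents that add atoms: sodium periodate (oxygen source by way of OsO4), [Na+].[O-]I(=O)(=O)=O
Why: Lemieux–Johnson oxidation cleaves the electron-rich terminal alkene to the C5 aldehyde while the electron-poor enol triflate should not react with OsO4, which is why the cleavage precedes the reduction of the triflate.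

Step 9
Reactants: 12 aldehyde enol triflate
Product: 13 aldehyde with C9=C11 and C12 as CH2
Conditions: Pd(OAc)2 (5 mol %), PPh3, n-Bu3N, HCO2H, DMF, 60 °C
Reagents that add atoms: none
Why: palladium-catalysed formate reduction of the enol triflate (oxidative addition to zerovalent palladium, formate exchange, loss of CO2, C–H reductive elimination) replaces OTf by H without moving the double bond, so the alkene needed for the cascade sits at C9=C11.

Step 10
Reactants: 13 aldehyde; 14 ethyl 2-(triphenylphosphoranylidene)propanoate
Product: 16 ethyl (E,6S)-enoate EtO2C–C10(CH3)=C5H–C6H(CH2OH)–C8, via hydroxy aldehyde 15 (not isolated)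
Conditions: (R)-α,α-diphenylprolinol trimethylsilyl ether (20 mol %), 37 % aq. HCHO, pH 7 phosphate buffer, toluene, rt; organic phase separated; then 14, toluene, rt → 40 °C
Reagents that add atoms: formaldehyde, C=O
Why: enamine-catalysed α-hydroxymethylation (cross-aldol with formaldehyde): in the (E)-enamine the CPh2OSiMe3 group covers one face so formaldehyde should add to the other and set C6 as 6S under catalyst control, and the labile β-hydroxy aldehyde is trapped at once by Wittig olefination, which gives the (E)-enoate.

Step 11
Reactants: 16 hydroxy enoate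
Product: 17 7-O-benzyl ether of 16
Conditions: 2-benzyloxy-1-methylpyridinium triflate, MgO, PhCF3, 85 °C
Reagents that add atoms: 2-benzyloxy-1-methylpyridinium triflate, C[n+]1ccccc1OCc1ccccc1.[O-]S(=O)(=O)C(F)(F)F
Why: neutral benzyl transfer from the pyridinium salt (SN1-type O-benzylation) protects the C7 hydroxyl without base, which could epimerise C6 (γ to the ester), and without acid, which could ionise the tertiary C16 ether.

Step 12
Reactants: 17 benzyl ether enoate
Product: 18 (E)-allylic alcohol (C1–OH)
Conditions: i-Bu2AlH (2.5 equiv), CH2Cl2, −78 °C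
Reagents that add atoms: none
Why: 1,2-reduction of the conjugated ester by i-Bu2AlH gives the allylic alcohol and leaves the alkenes, the ethers and C6 untouched.

Step 13
Reactants: 18 allylic alcohol
Product: 19 (E)-allylic bromide (C1–Br)
Conditions: CBr4, PPh3, CH2Cl2, 0 °C
Reagents that add atoms: carbon tetrabromide, BrC(Br)(Br)Br
Why: Appel reaction: bromide displaces the alkoxyphosphonium by SN2 at the primary carbon, so neither allylic shift nor loss of the (E) geometry is expected.

Step 14
Reactants: 20 benzyl acetoacetate
Product: 21 benzyl 2-methyl-3-oxobutanoate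
Conditions: K2CO3, MeI, acetone, reflux
Reagents that add atoms: iodomethane, CI
Why: C-alkylation of the β-keto ester enolate installs the methyl group that becomes C18 and leaves one α-hydrogen for radical formation.

Step 15
Reactants: 21 benzyl 2-methyl-3-oxobutanoate; 19 allylic bromide
Product: 23 benzyl 2-methyl-3-oxo ester BnO2C–C4H(CH3)–C3(=O)–C2H2–C1H2–C10(CH3)=C5H–C6H(CH2OBn)–C8 (bicyclooctene with C9=C11 and 16-OBOM; C4 epimers), via dianion 22 (not isolated)
Conditions: NaH, THF, 0 °C; n-BuLi, 0 °C; then 19, 0 °C → rt; AcOH quench
Reagents that add atoms: none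
Why: acetoacetate dianion alkylation: the terminal carbanion is the more reactive site and displaces the primary allylic bromide by SN2, which forms the C1–C2 bond and leaves C4 as the CH between the two carbonyl groups.

Step 16
Reactants: 23 benzyl 2-methyl-3-oxo ester
Product: 24 tetracyclic 3-keto benzyl ester with C11=C12, 7-OBn and 16-OBOM
Conditions: Mn(OAc)3·2H2O (2.2 equiv), Cu(OAc)2·H2O (0.5 equiv), degassed AcOH, 25 °C
Reagents that add atoms: none
Why: Mn(OAc)3 (trivalent manganese) oxidises the enolised β-keto ester to the C4 radical, which adds 6-endo-trig to C5 through a chair; the tertiary C10 radical then adds 5-exo-trig to C9 of the bicyclooctene, and Cu(OAc)2 (divalent copper) converts the secondary C11 radical into the C11=C12 alkene by oxidative elimination, the closest known reaction type being the Mn(OAc)3/Cu(OAc)2 tandem oxidative radical cyclisation of unsaturated 2-methyl-3-oxo esters. Ring A closes by the C4–C5 bond (6-endo) and ring B by the C9–C10 bond (5-exo). C5 is set by C6: with H6 eclipsing C5=C10 to avoid A(1,3) strain with the C20 methyl, the radical should enter anti to the bulky C8, on the side of C7; C4 is set by the chair, which places the ester axial and so syn to C20. C10 is set by closure of ring B from the equatorial direction of the ring A chair (trans fusion, C20 axial); C9 is set by the C6–C8 tether and the bicycle, since only the face turned to the C14 bridge can be reached. The selectivities needed are 6-endo over 5-exo in the first closure (the C10 methyl makes C5 the less substituted terminus and C10 a tertiary radical), cyclisation of the C10 radical ahead of its oxidation (substoichiometric Cu(OAc)2), and no capture of C11 by O16 (secured by the BOM ether). The quaternary C4 of the product cannot enolise, so further oxidation is not expected.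

Step 17
Reactants: 24 tetracyclic keto ester
Product: 25 3-axial alcohol of 24
Conditions: LiBH(s-Bu)3, THF, −78 °C; then H2O
Reagents that add atoms: none
Why: the bulky trialkylborohydride should attack the C3 ketone from the equatorial direction, giving the axial alcohol (cis to C18, trans to the C19 ester) without touching the hindered ester or the alkene.

Step 18
Reactants: 25 3-axial alcohol
Product: 26 target acid CNP0170663.1
Conditions: H2 (1 atm), Pd(OH)2/C, EtOAc/MeOH, rt
Reagents that add atoms: none
Why: heterogeneous hydrogenation saturates C11=C12 (no new stereocentre) and hydrogenolysis cleaves the benzyl ester, the benzyl ether and the benzyloxymethyl ether (its hemiformal loses formaldehyde), which should give the target.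

## Compound list

1 | 1-(4-hydroxyphenyl)propan-2-one | CC(=O)Cc1ccc(O)cc1 | starting material
2 | allyltrimethylsilane | C=CC[Si](C)(C)C | starting material
3 | 4-allyl-4-(2-oxopropyl)cyclohexa-2,5-dien-1-one (achiral; C4 of the dienone becomes C8) | C=CCC1(CC(C)=O)C=CC(=O)C=C1 | intermediate
4 | 16-O-diethoxy(methyl)silyl ether of 5 | C=CC[C@@]12C[C@@H](C(=O)C=C1)[C@@](C)(O[Si](C)(OCC)OCC)C2 | intermediate (not isolated)
5 | 5-allyl-7-endo-hydroxy-7-exo-methylbicyclo[3.2.1]oct-3-en-2-one (12-ketone, C9=C11, allyl on C8, 16-OH endo; C8, C13, C16 as in the target) | C=CC[C@@]12C[C@@H](C(=O)C=C1)[C@@](C)(O)C2 | intermediate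
6 | 16-O-benzyloxymethyl ether of 5 | C=CC[C@@]12C[C@@H](C(=O)C=C1)[C@@](C)(OCOCc3ccccc3)C2 | intermediate
7 | 9,11-exo-epoxide of 6 (epoxide oxygen on the C14 side, 12-ketone kept) | C=CC[C@@]12C[C@@H](C(=O)[C@H]3O[C@H]31)[C@@](C)(OCOCc4ccccc4)C2 | intermediate
8 | allylic alcohol: 9-exo-OH, C11=C12, allyl on C8, 16-OBOM | C=CC[C@@]12C[C@@H](C=C[C@H]1O)[C@@](C)(OCOCc3ccccc3)C2 | intermediate
9 | transposed enone: C9=O, C11=C12 | C=CC[C@@]12C[C@@H](C=CC1=O)[C@@](C)(OCOCc3ccccc3)C2 | intermediate
10 | lithium enolate O–C9=C11 | [Li+].C=CC[C@@]12C[C@@H](CC=C1[O-])[C@@](C)(OCOCc3ccccc3)C2 | intermediate (not isolated)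
11 | enol triflate C9(OTf)=C11, C12 = CH2 | C=CC[C@@]12C[C@@H](CC=C1OS(=O)(=O)C(F)(F)F)[C@@](C)(OCOCc3ccccc3)C2 | intermediate
12 | aldehyde C8–CH2–CHO with the enol triflate kept | O=CC[C@@]12C[C@@H](CC=C1OS(=O)(=O)C(F)(F)F)[C@@](C)(OCOCc3ccccc3)C2 | intermediate
13 | aldehyde C8–C6H2–C5HO with C9=C11 and C12 = CH2 | O=CC[C@@]12C[C@@H](CC=C1)[C@@](C)(OCOCc3ccccc3)C2 | intermediate
14 | ethyl 2-(triphenylphosphoranylidene)propanoate | CCOC(=O)C(C)=P(c1ccccc1)(c1ccccc1)c1ccccc1 | starting material
15 | (6S)-β-hydroxy aldehyde: C6 bears CHO (C5), CH2OH (C7) and C8 | O=C[C@H](CO)[C@@]12C[C@@H](CC=C1)[C@@](C)(OCOCc3ccccc3)C2 | intermediate (not isolated)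
16 | ethyl (E,6S)-enoate EtO2C–C10(CH3)=C5H–C6H(CH2OH)–C8 | CCOC(=O)/C(C)=C/[C@H](CO)[C@@]12C[C@@H](CC=C1)[C@@](C)(OCOCc3ccccc3)C2 | intermediate
17 | 7-O-benzyl ether of 16 | CCOC(=O)/C(C)=C/[C@H](COCc4ccccc4)[C@@]12C[C@@H](CC=C1)[C@@](C)(OCOCc3ccccc3)C2 | intermediate
18 | (E)-allylic alcohol HOC1H2–C10(CH3)=C5H–C6H(CH2OBn)–C8 | OC/C(C)=C/[C@H](COCc4ccccc4)[C@@]12C[C@@H](CC=C1)[C@@](C)(OCOCc3ccccc3)C2 | intermediate
19 | (E)-allylic bromide (C1–Br) | BrC/C(C)=C/[C@H](COCc4ccccc4)[C@@]12C[C@@H](CC=C1)[C@@](C)(OCOCc3ccccc3)C2 | intermediate
20 | benzyl acetoacetate | CC(=O)CC(=O)OCc1ccccc1 | starting material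
21 | benzyl 2-methyl-3-oxobutanoate | CC(=O)C(C)C(=O)OCc1ccccc1 | intermediate
22 | sodium lithium dianion (1,3-dienolate) of 21 | [Na+].[Li+].C=C([O-])C(C)=C([O-])OCc1ccccc1 | intermediate (not isolated)
23 | cyclisation precursor: benzyl 2-methyl-3-oxo ester tethered through C1–C2 to the (E)-C5=C10 alkene, (6S)-CH2OBn, bicyclooctene with C9=C11 and 16-OBOM; C4 epimers | O=C(OCc1ccccc1)C(C)C(=O)CC/C(C)=C/[C@H](COCc1ccccc1)[C@@]12C[C@@H](CC=C1)[C@@](C)(OCOCc3ccccc3)C2 | intermediate
24 | tetracyclic 3-keto benzyl ester, C11=C12, 7-OBn, 16-OBOM; trans A/B, C19 ester axial and syn to C20, H9 syn to C15 | C[C@@]12CCC(=O)[C@@](C)(C(=O)OCc4ccccc4)[C@H]1[C@H](COCc4ccccc4)[C@@]13C[C@@H](C=C[C@@H]21)[C@@](C)(OCOCc4ccccc4)C3 | intermediate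
25 | 3-axial alcohol of 24 (OH cis to C18, trans to C19) | C[C@@]12CC[C@H](O)[C@@](C)(C(=O)OCc4ccccc4)[C@H]1[C@H](COCc4ccccc4)[C@@]13C[C@@H](C=C[C@@H]21)[C@@](C)(OCOCc4ccccc4)C3 | intermediate
26 | CNP0170663.1: 3,7,16-trihydroxy C19 acid | C[C@@]12CC[C@H](O)[C@@](C)(C(=O)O)[C@H]1[C@H](CO)[C@@]13C[C@@H](CC[C@@H]21)[C@@](C)(O)C3 | target

## Step count and risks

Total: 18 steps. Longest linear sequence: 17 steps (steps 1–13 and 15–18); step 14 is a one-step side branch.

Steps most likely to fail:

1. Step 2 (proposed new method). What may go wrong: the catalyst may fail to tell the two enantiotopic enones apart, because the allyl and 2-oxopropyl groups on C8 are of similar size, so the bicycle would form with low enantiomeric purity; reduction of the second enone is a lesser risk. Fallback with known chemistry: starting from 3, reductive aldol cyclisation with stoichiometric [(Ph3P)CuH]6 in toluene (no chiral ligand, dilute HCl work-up) should give racemic 5 with the same diastereoselectivity at C16. The enantiomers are then separated by preparative chromatography on a chiral stationary phase. This returns 5 to the route and sets aside its mirror image, the enantiomeric hydroxy enone F1.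

2. Step 16. What may go wrong: oxidation of the tertiary C10 radical before the slow closure onto the hindered C9, a slow first closure at the congested C5, or closure of ring B on the other face of C10 (cis A/B fusion). Fallback, a reductive chain cyclisation without metal oxidants: starting from 23, bromination at C4 (NBS, Mg(ClO4)2 cat., EtOAc) gives the 4-bromo keto ester F2. Slow addition of Bu3SnH with AIBN in refluxing benzene generates the same C4 radical, which should cyclise in the same order; the C11 radical is quenched by hydrogen transfer to give the 11,12-dihydro tetracycle F3. LiBH(s-Bu)3 then gives the 3-axial alcohol F4, and hydrogenolysis over Pd(OH)2/C removes the three benzyl-type groups and returns the route at 26.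

3. Step 10. What may go wrong: erosion of facial selectivity at C6 if the catalyst's preference and the bias of the neighbouring quaternary C8 are mismatched, dehydration of the β-hydroxy aldehyde, and slow olefination of the hindered aldehyde. Fallback, auxiliary-controlled alkylation: starting from 13, Pinnick oxidation (NaClO2, NaH2PO4, 2-methyl-2-butene) gives the acid F5. The mixed anhydride (PivCl, Et3N) and lithiated (R)-4-benzyloxazolidin-2-one give the imide F6. Its sodium enolate (NaN(SiMe3)2, THF, −78 °C) is alkylated by BnOCH2Cl on the face away from the auxiliary's benzyl group (Evans alkylation) to give the benzyloxymethyl imide F7, with C6 configured as in 17. LiBH4 cleaves the auxiliary to the primary alcohol F8, Dess–Martin oxidation gives the aldehyde F9, and Wittig reaction with 14 returns the route at 17.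

Further compounds

F1 | step 2 | enantiomer of hydroxy enone 5 | C=CC[C@]12C[C@H](C(=O)C=C1)[C@](C)(O)C2
F2 | step 16 | 4-bromo derivative of 23 (benzyl 2-bromo-2-methyl-3-oxo ester, C4 epimers) | O=C(OCc1ccccc1)C(C)(Br)C(=O)CC/C(C)=C/[C@H](COCc1ccccc1)[C@@]12C[C@@H](CC=C1)[C@@](C)(OCOCc3ccccc3)C2
F3 | step 16 | 11,12-dihydro derivative of 24 | C[C@@]12CCC(=O)[C@@](C)(C(=O)OCc4ccccc4)[C@H]1[C@H](COCc4ccccc4)[C@@]13C[C@@H](CC[C@@H]21)[C@@](C)(OCOCc4ccccc4)C3
F4 | step 16 | 11,12-dihydro derivative of 25 | C[C@@]12CC[C@H](O)[C@@](C)(C(=O)OCc4ccccc4)[C@H]1[C@H](COCc4ccccc4)[C@@]13C[C@@H](CC[C@@H]21)[C@@](C)(OCOCc4ccccc4)C3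
F5 | step 10 | carboxylic acid from 13 (C8–CH2–CO2H) | OC(=O)C[C@@]12C[C@@H](CC=C1)[C@@](C)(OCOCc3ccccc3)C2
F6 | step 10 | N-acyl (R)-4-benzyloxazolidin-2-one of F5 | O=C(C[C@@]12C[C@@H](CC=C1)[C@@](C)(OCOCc3ccccc3)C2)N1C(=O)OC[C@H]1Cc1ccccc1
F7 | step 10 | α-benzyloxymethyl imide (C6 as in 17) | O=C([C@H](COCc4ccccc4)[C@@]12C[C@@H](CC=C1)[C@@](C)(OCOCc3ccccc3)C2)N1C(=O)OC[C@H]1Cc1ccccc1
F8 | step 10 | primary alcohol: C6 bears CH2OH, CH2OBn and C8 | OC[C@H](COCc4ccccc4)[C@@]12C[C@@H](CC=C1)[C@@](C)(OCOCc3ccccc3)C2
F9 | step 10 | aldehyde: C6 bears CHO, CH2OBn and C8 | O=C[C@H](COCc4ccccc4)[C@@]12C[C@@H](CC=C1)[C@@](C)(OCOCc3ccccc3)C2
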